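A flat stretch in a table of low percentages is easily read as a plateau, yet readings scattering by 0.3 percentage points can hide a slow fall.

common to all: starting material 0.80 M

| flask | coupling partner | second substrate | remark | time |
|---|---|---|---|---|
| gamma | 1 equiv | 0.28 equiv (fed, over 2.5 h) | run made earlier |  |
| theta | 1 equiv | 0.44 equiv (fed, over 2.5 h) | run made earlier |  |
| flask | 1.00 equiv | 0.200 equiv (fed, over 2.5 h) |  | 8.0 d |

- gamma (time / d: target / %, starting material / %): 0.417: 6.0, 93.8; 1.25: 4.4, 95.2; 2.50: 2.3, 97.3; 4.00: 1.6, 98.1; 5.00: 1.5, 98.0; 6.00: 2.3, 98.2
- theta (time / d: target / %, starting material / %): 0.417: 6.0, 94.1; 1.25: 4.5, 95.6; 2.50: 2.9, 97.0; 4.00: 1.4, 98.0; 5.00: 1.7, 98.3; 6.00: 1.5, 98.0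

(scatter of a reading: 0.3 percentage points)

* concentration of target at 8.0 d, in M
* concentration of starting material at 8.0 d, in M

Gamma and theta differ in target by at most 0.8 points, in no steady direction, though theta got more second substrate, so their readings are pooled. The flask has less second substrate than either, and is assumed to follow them. Target and starting material sum close to the charge, so one target molecule appears to shuttle: it falls back, then forms again on meeting coupling partner. Its share should then follow the free coupling partner, which no table shows. If coupling partner is lost by pairs meeting (a second-order decay), that loss slows as it thins, and the fall shows as a straight rise in N, the parts of charge per part of target.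

N reads 16.7 at 0.417 d and 60.0 for the last readings, centred on 5.00 d. So f = 9.46 d⁻¹, the fade rate, the daily rise of N. Carried to 8.0 d, it gives N = 88.4, so 0.00905 M of target and 0.791 M of starting material.

The forecast, with 0.013 M of target and 0.787 M of starting material, has the target “settling at a small equilibrium-like or steady level”, which puts it higher than this line.

The flask gives 0.00963 M of target and 0.788 M of starting material.

    starting material + coupling partner ⇌ target (K = 0.120 M⁻¹, k = 0.0290 M⁻¹ h⁻¹)
    coupling partner + target → over-reaction product (k = 0.00220 M⁻¹ h⁻¹)
    2 coupling partner → self-condensation product (k = 0.0240 M⁻¹ h⁻¹)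
    second substrate + coupling partner ⇌ second product (K = 4.10 M⁻¹, k = 0.0250 M⁻¹ h⁻¹)

The flask's target thus stands at N = 83.1, against 88.4 on the line. The largest single effect on the flask's target is its back reaction to starting material and coupling partner: without it, the same flask holds 0.384 M of target. The self-condensation of coupling partner is a part of the fade: with that step removed, the flask holds 0.0529 M. Now carry f to the neighbour flask with 0.600 equiv of coupling partner. The line's value at time zero, 12.7, grows with the smaller charge to 21.2, while f stays. N at 8.0 d becomes 96.8, or 0.00826 M of target, and that neighbour flask gives 0.00846 M.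

All runs were computed on assumed constants; scatter was added.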